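**Plan**
1. Numbering: oxan-4-one O1, C2 (bears ring A), C3, C4 (C=O), C5, C6; side chain C1′ (carbinol) and C2′ (CH2 on ring B). Cuts: C2–C3 (key step), C2–O1 (acetalisation), C4–C5 (acetylide + epoxide), C5–C6 (ylide CH2), C2′–ring B (Grignard + epoxide).
2. Enabling feature: C2 is an aldehyde-level carbon. It is bonded to O1 and to the electron-rich guaiacyl ring A and lies β to the C4 ketone. O1 and the C1′ hydroxyl are the two oxygens of an anti-1,2-diol.
3. The ring A aldehyde is therefore parked on both oxygens as a temporary 1,3-dioxolane, whose bond from C2 to the C1′ oxygen is absent from the target. This ring protects the diol, removes the need to tell the two hydroxyls apart, and stores the C2 cation.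
4. Key event: Lewis-acid opening of the dioxolane and capture of the oxocarbenium ion by a C3=C4 enol acetate. This closes the oxanone (the last ring), unveils the ketone, sets C2 and releases the C1′ oxygen as its acetate.
5. Forward order: ring B Grignard + (S)-epichlorohydrin → ylide homologation → epoxidation → acetylide → temporary dioxolane with ring A → enol acetate → oxanone → deacetylation → debenzylation.
6. Stereochemistry: C1′ (S) comes from (S)-epichlorohydrin. C6 (R) comes from a matched Sharpless epoxidation (erythro). C2 (S) comes from 1,3-induction by C6 in the chair of the key step (2,6-cis).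

Key step: step 7

Remark: the acetal carbon of the two dioxolane intermediates forms as a mixture of epimers. It is left undefined in their SMILES because it becomes planar in the key step, so both epimers converge.

Step 1
Reactants: 1 1-(benzyloxy)-4-bromobenzene; 2 (S)-epichlorohydrin
Product: 5 (2S)-2-[4-(benzyloxy)benzyl]oxirane, via Grignard reagent 3 (not isolated), via chlorohydrin 4 (not isolated)
Conditions: Mg, THF, reflux; CuBr·SMe2 (10 mol %), 2, THF, −40 to 0 °C; H2O; then NaOH, Et2O–H2O, rt
Reagents that add atoms: none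
Why: Copper-catalysed Grignard opening of a terminal epoxide takes place at the unsubstituted ring carbon faster than any attack on the C–Cl bond, and the intramolecular Williamson closure of chlorohydrin 4 then moves the oxirane without touching the C–O stereocentre, so the S configuration of 2 (the later C1′) is carried over unchanged.

Step 2
Reactants: 5 (2S)-2-[4-(benzyloxy)benzyl]oxirane
Product: 6 (2S)-1-[4-(benzyloxy)phenyl]but-3-en-2-ol
Conditions: Me3S+ I− (3 equiv), n-BuLi (2.9 equiv), THF, −10 °C to rt
Reagents that add atoms: trimethylsulfonium iodide, C[S+](C)C.[I-]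
Why: Excess dimethylsulfonium methylide (Corey–Chaykovsky reagent) opens the terminal epoxide at its CH2 group and the γ-oxido sulfonium salt loses Me2S by base-induced elimination, a well-precedented one-carbon epoxide-to-allylic-alcohol homologation that leaves the carbinol centre untouched.

Step 3
Reactants: 6 (2S)-1-[4-(benzyloxy)phenyl]but-3-en-2-ol
Product: 7 (1S)-2-[4-(benzyloxy)phenyl]-1-[(2R)-oxiran-2-yl]ethan-1-ol (erythro)
Conditions: Ti(OiPr)4 (20 mol %), L-(+)-diisopropyl tartrate (24 mol %), t-BuOOH (1.5 equiv, decane), 4 Å molecular sieves, CH2Cl2, −20 °C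
Reagents that add atoms: tert-butyl hydroperoxide, CC(C)(C)OO
Why: Sharpless asymmetric epoxidation in the matched sense: with L-(+)-diisopropyl tartrate the S enantiomer of a 1-substituted allyl alcohol is the fast-reacting one and is epoxidised to the erythro epoxy alcohol, so reagent and substrate control together set the R oxirane carbon (the later C6).

Step 4
Reactants: 7 (1S)-2-[4-(benzyloxy)phenyl]-1-[(2R)-oxiran-2-yl]ethan-1-ol
Product: 8 (2S,3R)-1-[4-(benzyloxy)phenyl]hex-5-yne-2,3-diol (anti)
Conditions: LiC≡CH·H2NCH2CH2NH2 (4 equiv), DMSO, 15 °C to rt; H2O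
Reagents that add atoms: lithium acetylide–ethylenediamine complex, [Li+].[C-]#C.NCCN
Why: SN2 opening of the terminal epoxide by acetylide at the primary carbon keeps both stereocentres, and a Payne equilibrium of the alkoxide is harmless because only the 1,2-epoxide offers an unhindered primary carbon.

Step 5
Reactants: 8 (2S,3R)-1-[4-(benzyloxy)phenyl]hex-5-yne-2,3-diol; 9 4-(benzyloxy)-3-methoxybenzaldehyde (O-benzylvanillin)
Product: 10 (4R,5S)-5-[4-(benzyloxy)benzyl]-2-[4-(benzyloxy)-3-methoxyphenyl]-4-(prop-2-yn-1-yl)-1,3-dioxolane (both epimers at C2 of the dioxolane)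
Conditions: 9 (1.1 equiv), PPTS (10 mol %), toluene, reflux, Dean–Stark trap
Reagents that add atoms: none
Why: Acid-catalysed acetalisation with azeotropic water removal breaks no C–O bond at C6 or C1′ and turns the anti-diol into the cis-4,5-disubstituted 1,3-dioxolane, the temporary ring that protects both hydroxyls and brings in C2 together with ring A.

Step 6
Reactants: 10 the alkynyl dioxolane
Product: 11 3-{(4R,5S)-5-[4-(benzyloxy)benzyl]-2-[4-(benzyloxy)-3-methoxyphenyl]-1,3-dioxolan-4-yl}prop-1-en-2-yl acetate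
Conditions: AcOH (2 equiv), [RuCl2(p-cymene)]2 (2 mol %), P(2-furyl)3 (4 mol %), Na2CO3 (8 mol %), toluene, 80 °C
Reagents that add atoms: acetic acid, CC(=O)O
Why: Ruthenium-catalysed Markovnikov hydroacyloxylation of a terminal alkyne, in which the tri(2-furyl)phosphine/carbonate catalyst directs acetate to the internal carbon, gives the 2-acetoxyallyl group under nearly neutral conditions that acetals and benzyl ethers tolerate.

Step 7
Reactants: 11 the enol acetate dioxolane
Product: 13 (1S)-1-{(2R,6S)-6-[4-(benzyloxy)-3-methoxyphenyl]-4-oxooxan-2-yl}-2-[4-(benzyloxy)phenyl]ethyl acetate, via oxocarbenium triflate 12 (not isolated)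
Conditions: Me3SiOTf (20 mol %), 2,6-di-tert-butyl-4-methylpyridine (30 mol %), CH2Cl2, −78 to 0 °C; Et3N quench
Reagents that add atoms: none
Why: Proposed new method: Me3SiOTf silylates the acetal oxygen that sits on C1′ and opens the temporary dioxolane reversibly to the (E)-oxocarbenium ion 12 (C2=O1+, stabilised by ring A), the terminal carbon of the enol acetate (C3) attacks C2, and the acetyl group of the resulting acyloxycarbenium ion leaves as AcOTf, which acetylates the C1′ silyl ether and returns Me3SiOTf, so the step is a catalytic isomerisation of 11 to 13. The closest known reaction types are the Lewis-acid (Mukaiyama-type) addition of enol acetates to acetals, the Prins–Sakurai cyclisation of cyclic acetals that carry an allylsilane, and the Petasis–Ferrier rearrangement; what lacks precedent is the combination of a 1,3-dioxolane, a tethered enol acetate and the O-to-O acetyl relay. The oxan-4-one ring closes in a 6-endo-trig mode (endo with respect to both C2=O1+ and C3=C4). The new stereocentre C2 is controlled by C6 through a chair transition state in which ring A and the C6 side chain are both equatorial, which gives the 2,6-cis (2S,6R) product, also the thermodynamic isomer. The selectivity needed is between the two acetal C–O bonds: cleavage of C2–O1 gives an ion that could only close a seven-membered ring, and since both openings are reversible the material should drain through the six-membered chair. The C6–O and C1′–O bonds are never broken, the hindered pyridine keeps TfOH from protonating the enol acetate, and attack of ring B on the cation is unlikely because the only reachable positions are meta to its benzyloxy group.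

Step 8
Reactants: 13 the oxanone acetate
Product: 14 (2S,6R)-2-[4-(benzyloxy)-3-methoxyphenyl]-6-{(1S)-2-[4-(benzyloxy)phenyl]-1-hydroxyethyl}oxan-4-one
Conditions: K2CO3 (20 mol %), MeOH–THF, 0 °C to rt
Reagents that add atoms: none
Why: Base-catalysed transesterification (Zemplén-type) removes the relay acetate, the phenols being still benzylated so that no quinone methide can form, and the 2,6-cis oxanone being the thermodynamic isomer so that a reversible retro-oxa-Michael event at C2 could not change the configuration.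

Step 9
Reactants: 14 the bis(benzyl ether) hydroxy ketone
Product: 15 (2S,6R)-2-(4-hydroxy-3-methoxyphenyl)-6-[(1S)-1-hydroxy-2-(4-hydroxyphenyl)ethyl]oxan-4-one (target)
Conditions: H2 (1 atm), 10% Pd/C, EtOAc, rt
Reagents that add atoms: none
Why: Catalytic hydrogenolysis cleaves the two aryl benzyl ethers much faster than the cyclic secondary C2–O1 benzylic ether or the ketone, so that stopping after uptake of two equivalents of H2 should deliver the target with all three stereocentres intact.

**Compound list**
1 | 1-(benzyloxy)-4-bromobenzene | Brc1ccc(OCc2ccccc2)cc1 | starting material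
2 | (S)-epichlorohydrin | ClC[C@@H]1CO1 | starting material
3 | 4-(benzyloxy)phenylmagnesium bromide | Br[Mg]c1ccc(OCc2ccccc2)cc1 | intermediate
4 | (2S)-1-[4-(benzyloxy)phenyl]-3-chloropropan-2-ol | ClC[C@@H](O)Cc1ccc(OCc2ccccc2)cc1 | intermediate
5 | (2S)-2-[4-(benzyloxy)benzyl]oxirane | C1O[C@H]1Cc2ccc(OCc3ccccc3)cc2 | intermediate
6 | (2S)-1-[4-(benzyloxy)phenyl]but-3-en-2-ol | C=C[C@@H](O)Cc1ccc(OCc2ccccc2)cc1 | intermediate
7 | (1S)-2-[4-(benzyloxy)phenyl]-1-[(2R)-oxiran-2-yl]ethan-1-ol | C1O[C@H]1[C@@H](O)Cc2ccc(OCc3ccccc3)cc2 | intermediate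
8 | (2S,3R)-1-[4-(benzyloxy)phenyl]hex-5-yne-2,3-diol | C#CC[C@@H](O)[C@@H](O)Cc1ccc(OCc2ccccc2)cc1 | intermediate
9 | 4-(benzyloxy)-3-methoxybenzaldehyde | COc1cc(C=O)ccc1OCc1ccccc1 | starting material
10 | (4R,5S)-5-[4-(benzyloxy)benzyl]-2-[4-(benzyloxy)-3-methoxyphenyl]-4-(prop-2-yn-1-yl)-1,3-dioxolane | C#CC[C@H]1OC(c2ccc(OCc3ccccc3)c(OC)c2)O[C@H]1Cc1ccc(OCc2ccccc2)cc1 | intermediate
11 | 3-{(4R,5S)-5-[4-(benzyloxy)benzyl]-2-[4-(benzyloxy)-3-methoxyphenyl]-1,3-dioxolan-4-yl}prop-1-en-2-yl acetate | C=C(OC(C)=O)C[C@H]1OC(c2ccc(OCc3ccccc3)c(OC)c2)O[C@H]1Cc1ccc(OCc2ccccc2)cc1 | intermediate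
12 | ring-opened (E)-oxocarbenium triflate with C1′ trimethylsilyl ether | C=C(OC(C)=O)C[C@@H]([O+]=Cc1ccc(OCc2ccccc2)c(OC)c1)[C@@H](O[Si](C)(C)C)Cc1ccc(OCc2ccccc2)cc1.[O-]S(=O)(=O)C(F)(F)F | intermediate
13 | (1S)-1-{(2R,6S)-6-[4-(benzyloxy)-3-methoxyphenyl]-4-oxooxan-2-yl}-2-[4-(benzyloxy)phenyl]ethyl acetate | COc1cc([C@@H]2CC(=O)C[C@H]([C@@H](OC(C)=O)Cc3ccc(OCc4ccccc4)cc3)O2)ccc1OCc1ccccc1 | intermediate
14 | (2S,6R)-2-[4-(benzyloxy)-3-methoxyphenyl]-6-{(1S)-2-[4-(benzyloxy)phenyl]-1-hydroxyethyl}oxan-4-one | COc1cc([C@@H]2CC(=O)C[C@H]([C@@H](O)Cc3ccc(OCc4ccccc4)cc3)O2)ccc1OCc1ccccc1 | intermediate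
15 | (2S,6R)-2-(4-hydroxy-3-methoxyphenyl)-6-[(1S)-1-hydroxy-2-(4-hydroxyphenyl)ethyl]oxan-4-one | COc1cc([C@@H]2CC(=O)C[C@H]([C@@H](O)Cc3ccc(O)cc3)O2)ccc1O | target

Total step count: 9. Longest linear sequence: 9 steps (1 to 15); aldehyde 9 is bought.

**Steps most likely to fail**

Risk 1, step 7 (bears the label "Proposed new method:").
- What may go wrong: the stabilised oxocarbenium ion may re-close to the acetal faster than the weakly nucleophilic enol acetate attacks. The enol acetate may be lost by protonolysis. The acetyl relay may fail to turn the catalyst over.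
- Fallback: known chemistry, with ring closure by a C–O bond instead of a C–C bond. It sets out from 11 and comes back at 14. Methanolysis of the enol acetate of 11 (K2CO3, MeOH) gives the methyl ketone F1. Its kinetic lithium enolate (LiN(iPr)2, THF, −78 °C) adds to aldehyde 9 to give the aldol F2. Mesylation and elimination (MsCl, Et3N) give the (E)-enone F3. Aqueous acetic acid takes off the arylidene acetal to give the dihydroxy enone F4. With catalytic DBU this closes by 6-endo-trig oxa-Michael addition of the C6 hydroxyl, under thermodynamic control, to the 2,6-cis oxanone 14.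

Risk 2, step 6.
- What may go wrong: Markovnikov selectivity of the acetate addition may be incomplete. The acetal oxygens may inhibit the catalyst. The acetal may be lost to acid at 80 °C.
- Fallback: another nucleophile and another oxidation level at C4. It sets out from 7 and comes back at 14. Opening of 7 with the Grignard reagent of (2-bromoallyl)trimethylsilane (Mg, THF; CuBr·SMe2 cat.) gives the allylsilane diol F5. Acetalisation with 9 (PPTS) gives the allylsilane dioxolane F6. Lewis-acid opening of the cyclic acetal with intramolecular Prins–Sakurai closure (Me3SiOTf, CH2Cl2, −78 °C) is a known reaction of cyclic acetals that carry an allylsilane, and it gives the 4-methylene oxane F7. Lemieux–Johnson cleavage (OsO4 cat., NaIO4) then gives 14.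

Risk 3, step 3.
- What may go wrong: epoxidation of the monosubstituted alkene may be slow. Long reaction times may bring titanium-promoted opening of the product and erosion of the erythro selectivity.
- Fallback: C6 is set by 1,2-induction in a carbonyl addition instead of by epoxidation. It sets out from 6 and comes back at 8. Silylation (TBSCl, imidazole) gives the silyl ether F8. Ozonolysis (O3, CH2Cl2, −78 °C; Me2S) gives the α-silyloxy aldehyde F9. BF3·OEt2-promoted SE2′ addition of allenyltributylstannane under Felkin–Anh control gives the anti homopropargylic alcohol F10. Desilylation (Bu4NF, THF) gives 8.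

**Further compounds**
F1 | step 7 | 1-{(4R,5S)-5-[4-(benzyloxy)benzyl]-2-[4-(benzyloxy)-3-methoxyphenyl]-1,3-dioxolan-4-yl}propan-2-one | CC(=O)C[C@H]1OC(c2ccc(OCc3ccccc3)c(OC)c2)O[C@H]1Cc1ccc(OCc2ccccc2)cc1
F2 | step 7 | 4-[4-(benzyloxy)-3-methoxyphenyl]-1-{(4R,5S)-5-[4-(benzyloxy)benzyl]-2-[4-(benzyloxy)-3-methoxyphenyl]-1,3-dioxolan-4-yl}-4-hydroxybutan-2-one (carbinol epimers) | O=C(CC(O)c1ccc(OCc2ccccc2)c(OC)c1)C[C@H]1OC(c2ccc(OCc3ccccc3)c(OC)c2)O[C@H]1Cc1ccc(OCc2ccccc2)cc1
F3 | step 7 | (3E)-4-[4-(benzyloxy)-3-methoxyphenyl]-1-{(4R,5S)-5-[4-(benzyloxy)benzyl]-2-[4-(benzyloxy)-3-methoxyphenyl]-1,3-dioxolan-4-yl}but-3-en-2-one | O=C(/C=C/c1ccc(OCc2ccccc2)c(OC)c1)C[C@H]1OC(c2ccc(OCc3ccccc3)c(OC)c2)O[C@H]1Cc1ccc(OCc2ccccc2)cc1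
F4 | step 7 | (1E,5R,6S)-1-[4-(benzyloxy)-3-methoxyphenyl]-7-[4-(benzyloxy)phenyl]-5,6-dihydroxyhept-1-en-3-one | O=C(/C=C/c1ccc(OCc2ccccc2)c(OC)c1)C[C@@H](O)[C@@H](O)Cc1ccc(OCc2ccccc2)cc1
F5 | step 6 | (2S,3R)-1-[4-(benzyloxy)phenyl]-5-[(trimethylsilyl)methyl]hex-5-ene-2,3-diol | C=C(C[Si](C)(C)C)C[C@@H](O)[C@@H](O)Cc1ccc(OCc2ccccc2)cc1
F6 | step 6 | (4R,5S)-5-[4-(benzyloxy)benzyl]-2-[4-(benzyloxy)-3-methoxyphenyl]-4-{2-[(trimethylsilyl)methyl]prop-2-en-1-yl}-1,3-dioxolane | C=C(C[Si](C)(C)C)C[C@H]1OC(c2ccc(OCc3ccccc3)c(OC)c2)O[C@H]1Cc1ccc(OCc2ccccc2)cc1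
F7 | step 6 | (1S)-1-{(2R,6S)-6-[4-(benzyloxy)-3-methoxyphenyl]-4-methylideneoxan-2-yl}-2-[4-(benzyloxy)phenyl]ethan-1-ol | COc1cc([C@@H]2CC(=C)C[C@H]([C@@H](O)Cc3ccc(OCc4ccccc4)cc3)O2)ccc1OCc1ccccc1
F8 | step 3 | {(2S)-1-[4-(benzyloxy)phenyl]but-3-en-2-yl}oxy(tert-butyl)dimethylsilane | C=C[C@@H](O[Si](C)(C)C(C)(C)C)Cc1ccc(OCc2ccccc2)cc1
F9 | step 3 | (2S)-3-[4-(benzyloxy)phenyl]-2-[(tert-butyldimethylsilyl)oxy]propanal | O=C[C@@H](O[Si](C)(C)C(C)(C)C)Cc1ccc(OCc2ccccc2)cc1
F10 | step 3 | (2S,3R)-1-[4-(benzyloxy)phenyl]-2-[(tert-butyldimethylsilyl)oxy]hex-5-yn-3-ol | C#CC[C@@H](O)[C@@H](O[Si](C)(C)C(C)(C)C)Cc1ccc(OCc2ccccc2)cc1
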